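## Retrosynthetic overview

- **Labels and feature.** C1 = quaternary carbon with the angular methyl, C2/C3 = ring A CH2, C4 = C(OH)(iPr), C5 = ring-fusion CH, C6 = CH–O-acyl, then C7, C8(Me)=C9, C10. Ring B without C1, that is C5–C6(O)–C7–C8(Me)–C9–C10, is the carbon pattern of a 2-methoxy-4-methylphenyl ring whose ipso carbon C5 already carries the C4–C3–C2 chain, so only C1 has to be inserted between C5 and C10.
- **Endgame.** The p-coumarate goes on last to diol 27. The C4/C5/C6 triad of 27 comes from enone 21 (C4(iPr)=C5–C6=O) by Luche reduction, hydroxyl-directed epoxidation, an epoxy alcohol to β-hydroxy ketone hydride shift, and hydroxyl-directed reduction.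
- **Middle.** 21 comes from methoxydiene 15 (selenoxide route to the C4=C5 enone, isopropyl conjugate addition, re-dehydrogenation). 15 comes from azulenone 11 by removing the C2 carbonyl through its enol triflate and a Birch-type 1,4-reduction of the C7–C10 diene, which places C8=C9.
- **Key disconnection.** 11 is opened to α-methyl diazoketone 9 (intramolecular Buchner reaction, bonds C1–C5 and C1–C10). 9 is made from the arylpropanoyl chloride and diazoethane, because diazo transfer to the corresponding ethyl ketone could not tell its two α-CH2 groups apart. Acid 5 comes from 2-hydroxy-4-methylbenzaldehyde and malonic acid.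
- **Ring order.** The benzene ring is bought; ring A and ring B are formed together in step 6 (ring A by the C1–C5 bond, ring B by expansion of the arene); no ring is formed afterwards.

Key step: step 6

Remarks on the chemistry:
- The sense of induction of the copper–bis(oxazoline) catalyst on this α-methyl diazoketone cannot be predicted with confidence. The (S,S)-ligand is written; the equally available (R,R)-ligand would be used if the (8aS)-azulenone were to predominate.
- In azulene names, C1 of the text = C8a, C2 = C1, C3 = C2, C4 = C3, C5 = C3a, C6 = C4, C7 = C5, C8 = C6, C9 = C7, C10 = C8.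
- C3a of 16 and 17 and C3 of 20 are drawn without descriptor; these centres become sp2 again in the same or the next step.

## Route

Step 1
Reactants: 1 2-hydroxy-4-methylbenzaldehyde
Product: 2 2-methoxy-4-methylbenzaldehyde
Conditions: MeI, K2CO3, DMF, 23 °C
Reagents that add atoms: iodomethane, CI
Why: Williamson O-methylation of the phenoxide by SN2 on iodomethane; the aldehyde is not affected.

Step 2
Reactants: 2 2-methoxy-4-methylbenzaldehyde; 3 malonic acid
Product: 4 (2E)-3-(2-methoxy-4-methylphenyl)prop-2-enoic acid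
Conditions: pyridine, piperidine (cat.), 100 °C
Reagents that add atoms: none
Why: Knoevenagel–Doebner condensation with decarboxylation should give the (E)-cinnamic acid.

Step 3
Reactants: 4 (2E)-3-(2-methoxy-4-methylphenyl)prop-2-enoic acid
Product: 5 3-(2-methoxy-4-methylphenyl)propanoic acid
Conditions: H2 (1 atm), 10% Pd/C, EtOAc, 23 °C
Reagents that add atoms: none
Why: Heterogeneous hydrogenation of the conjugated C=C; arene, aryl ether and acid are inert at 1 atm.

Step 4
Reactants: 6 N-ethyl-N-nitrosourea
Product: 7 diazoethane (dried ethereal solution, used cold at once)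
Conditions: 40% aq KOH, Et2O, 0 °C
Reagents that add atoms: none
Why: Base-induced fragmentation of the N-nitrosourea is the standard generation of a diazoalkane, which is extracted into ether and never concentrated.

Step 5
Reactants: 5 3-(2-methoxy-4-methylphenyl)propanoic acid; 7 diazoethane
Product: 9 2-diazo-5-(2-methoxy-4-methylphenyl)pentan-3-one, via acid chloride 8 (not isolated)
Conditions: (COCl)2, DMF (cat.), CH2Cl2, 0 → 23 °C; concentrate; then 7 (3 equiv), Et2O, −20 → 0 °C
Reagents that add atoms: oxalyl chloride, O=C(Cl)C(=O)Cl (supplies only the chlorine of intermediate 8; all atoms of 9 come from 5 and 7)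
Why: Acylation of the diazoalkane by the acid chloride (Arndt–Eistert-type diazoketone synthesis, a second equivalent of 7 taking up HCl) puts the diazo group and its methyl on one defined carbon.

Step 6
Reactants: 9 2-diazo-5-(2-methoxy-4-methylphenyl)pentan-3-one
Product: 11 (8aR)-4-methoxy-6,8a-dimethyl-3,8a-dihydroazulen-1(2H)-one, via norcaradiene 10 (not isolated)
Conditions: [Cu(MeCN)4]PF6 (5 mol%), 2,2'-(propane-2,2-diyl)bis[(4S)-4-tert-butyl-4,5-dihydro-1,3-oxazole] (6 mol%), CH2Cl2, 40 °C, slow addition of 9 over 4 h; filtration through Et3N-washed silica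
Reagents that add atoms: none
Why: Loss of N2 from 9 at monovalent copper gives an electrophilic α-methyl α-acyl copper carbenoid whose carbon C1 adds across the C5–C10 bond of the tethered anisole ring, an intramolecular arene cyclopropanation (Buchner reaction) of the kind known for aryl-tethered α-diazoketones with copper–bis(oxazoline) and dirhodium catalysts, and this gives norcaradiene 10. Ring A closes in this [2+1] addition as a five-membered ring through the C1–C5 bond (the C2–C3–C4 tether makes attack at the ipso carbon 5-exo-like, the C1–C10 bond completing the cyclopropane), and ring B forms when 10 undergoes thermally allowed disrotatory six-electron electrocyclic opening of the C5–C10 bond, which expands the benzene ring to the cycloheptatriene. C1, the only stereocentre, is set by the C2-symmetric bis(oxazoline) ligand on copper, which selects the enantioface of the arene π bond that meets the carbenoid, and the ring opening does not touch it. The step needs regioselectivity for C5–C10 over C5–C6, which the methoxy group secures by shielding its own ortho carbon, and chemoselectivity over 1,2-hydride shift from the carbenoid methyl and over oxonium ylide formation, which the fast five-ring-forming addition under slow addition should secure. The 8a-methyl prevents tautomerisation of the trienone, but acid would still rearrange it to a 1-methyl-2-tetralone and hydrolyse the enol ether, so all handling is acid-free.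

Step 7
Reactants: 11 (8aR)-4-methoxy-6,8a-dimethyl-3,8a-dihydroazulen-1(2H)-one
Product: 12 (8aR)-4-methoxy-6,8a-dimethyl-3,8a-dihydroazulen-1-yl trifluoromethanesulfonate
Conditions: KN(SiMe3)2, THF, −78 °C; PhNTf2, −78 → 0 °C
Reagents that add atoms: N-phenylbis(trifluoromethanesulfonimide), O=S(=O)(N(c1ccccc1)S(=O)(=O)C(F)(F)F)C(F)(F)F
Why: Enol triflate formation; C3 is the only enolisable position because C1 is quaternary, and the methoxytriene is stable to base.

Step 8
Reactants: 12 (8aR)-4-methoxy-6,8a-dimethyl-3,8a-dihydroazulen-1-yl trifluoromethanesulfonate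
Product: 13 (8aR)-4-methoxy-6,8a-dimethyl-3,8a-dihydroazulene
Conditions: Pd(OAc)2 (5 mol%), PPh3 (10 mol%), HCO2H, Bu3N, DMF, 60 °C
Reagents that add atoms: none
Why: Palladium-catalysed formate reduction of the enol triflate (oxidative addition to zerovalent palladium, formate decarboxylation, C–H reductive elimination) removes the C2 oxygen without a radical or cation next to the vinyl-substituted quaternary C1, where skeletal shifts would be expected.

Step 9
Reactants: 13 (8aR)-4-methoxy-6,8a-dimethyl-3,8a-dihydroazulene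
Product: 14 (8aS)-4-methoxy-6,8a-dimethyl-3,5,8,8a-tetrahydroazulene (same spatial arrangement at C8a; only the priority order changes)
Conditions: Li, liquid NH3/THF, tBuOH (2.2 equiv), −78 °C; solid NH4Cl
Reagents that add atoms: none
Why: Birch-type dissolving-metal reduction: the triene radical anion should be protonated at C10, the terminus remote from the methoxy group, and the resulting pentadienyl anion (C5/C7/C9, OMe on the nodal C6) at its central carbon C7, as in anisole reductions, leaving the enol ether C5=C6, the new C8=C9 and the isolated C2=C3 untouched.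

Step 10
Reactants: 14 (8aS)-4-methoxy-6,8a-dimethyl-3,5,8,8a-tetrahydroazulene
Product: 15 (8aR)-4-methoxy-6,8a-dimethyl-1,2,3,5,8,8a-hexahydroazulene
Conditions: H2 (1 atm), RhCl(PPh3)3 (5 mol%), benzene, 23 °C
Reagents that add atoms: none
Why: Homogeneous hydrogenation with RhCl(PPh3)3 should select the cis-disubstituted cyclopentene C2=C3 over the trisubstituted C8=C9 and the tetrasubstituted enol ether.

Step 11
Reactants: 15 (8aR)-4-methoxy-6,8a-dimethyl-1,2,3,5,8,8a-hexahydroazulene
Product: 18 (8aR)-6,8a-dimethyl-1,2,8,8a-tetrahydroazulen-4(5H)-one, via selenide 16 (not isolated), via selenoxide 17 (not isolated)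
Conditions: PhSeCl (1.05 equiv), pyridine, CH2Cl2, −78 °C; aq NaHCO3; then NaIO4, THF/MeOH/H2O, 0 → 23 °C
Reagents that add atoms: water, O (carbonyl oxygen of 18); benzeneselenenyl chloride, Cl[Se]c1ccccc1, and sodium periodate, [Na+].[O-]I(=O)(=O)=O, add atoms only to intermediates 16 and 17
Why: Selenenylation of the enol ether at its nucleophilic carbon C5 (regiodefined, whereas enolisation of the free ketone would go to the allylic C7), hydrolysis, and selenoxide syn-elimination, which can only use a C4–H because C1 is quaternary, should give the C4=C5 enone.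

Step 12
Reactants: 18 (8aR)-6,8a-dimethyl-1,2,8,8a-tetrahydroazulen-4(5H)-one; 19 isopropylmagnesium chloride
Product: 20 (8aR)-3-isopropyl-6,8a-dimethyl-4-(trimethylsilyloxy)-1,2,3,5,8,8a-hexahydroazulene (C3 configuration undefined)
Conditions: iPrMgCl (1.5 equiv), CuBr·SMe2 (10 mol%), Me3SiCl (2 equiv), THF, −78 °C; Et3N, cold aq NaHCO3
Reagents that add atoms: chlorotrimethylsilane, C[Si](C)(C)Cl
Why: Copper-catalysed conjugate addition of the Grignard reagent to the unsubstituted β-carbon C4, accelerated and trapped by Me3SiCl, gives the regiodefined C5=C6 silyl enol ether faster than the Grignard reagent can deprotonate C7.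

Step 13
Reactants: 20 (8aR)-3-isopropyl-6,8a-dimethyl-4-(trimethylsilyloxy)-1,2,3,5,8,8a-hexahydroazulene
Product: 21 (8aR)-3-isopropyl-6,8a-dimethyl-1,2,8,8a-tetrahydroazulen-4(5H)-one
Conditions: Pd(OAc)2 (1.1 equiv), MeCN, 23 °C
Reagents that add atoms: none
Why: Saegusa–Ito oxidation: the palladium enolate formed at C5 on the face away from the isopropyl group is syn to the single β-hydrogen (C4–H), and β-hydride elimination should give the tetrasubstituted enone.

Step 14
Reactants: 21 (8aR)-3-isopropyl-6,8a-dimethyl-1,2,8,8a-tetrahydroazulen-4(5H)-one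
Product: 22 (4R,8aR)-3-isopropyl-6,8a-dimethyl-1,2,4,5,8,8a-hexahydroazulen-4-ol (hydroxyl cis to the 8a-methyl)
Conditions: NaBH4, CeCl3·7H2O, MeOH, −78 °C
Reagents that add atoms: none
Why: Luche 1,2-reduction; the angular methyl lies over one face of the twisted C6 carbonyl (chair-like ring B), so hydride should enter from the opposite face and set C6 with the hydroxyl cis to the methyl.

Step 15
Reactants: 22 (4R,8aR)-3-isopropyl-6,8a-dimethyl-1,2,4,5,8,8a-hexahydroazulen-4-ol
Product: 23 (3R,3aS,4R,8aR)-3,3a-epoxy-3-isopropyl-6,8a-dimethyl-1,2,3,3a,4,5,8,8a-octahydroazulen-4-ol (epoxide oxygen and hydroxyl both cis to the 8a-methyl)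
Conditions: VO(acac)2 (5 mol%), tBuOOH (1.3 equiv, decane), CH2Cl2, 0 °C
Reagents that add atoms: tert-butyl hydroperoxide, CC(C)(C)OO
Why: Hydroxyl-directed vanadium-catalysed epoxidation delivers oxygen from the vanadate ester of C6–OH to the same face of the tetrasubstituted allylic C4=C5, setting C4 and C5, and should be faster than reaction at the homoallylic trisubstituted C8=C9.

Step 16
Reactants: 23 (3R,3aS,4R,8aR)-3,3a-epoxy-3-isopropyl-6,8a-dimethyl-1,2,3,3a,4,5,8,8a-octahydroazulen-4-ol
Product: 25 (3R,3aR,8aR)-3-isopropyl-6,8a-dimethyl-3-(triethylsilyloxy)-2,3,3a,5,8,8a-hexahydroazulen-4(1H)-one, via silyl ether 24 (not isolated)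
Conditions: Et3SiOTf (1.2 equiv), iPr2NEt (1.5 equiv), 4 Å sieves, CH2Cl2, −78 → −40 °C
Reagents that add atoms: triethylsilyl trifluoromethanesulfonate, CC[Si](CC)(CC)OS(=O)(=O)C(F)(F)F
Why: Semipinacol rearrangement of the epoxy silyl ether with 1,2-hydride shift (non-aldol aldol process): silyl triflate opens the epoxide at C5, and the C6–H, which is anti-periplanar to the breaking C5–O bond in the syn epoxy ether while C7 is held syn-clinal by ring B, migrates with inversion, so C5–H ends trans to the angular methyl, C4 keeps its oxygen as the silyl ether and C6 becomes the ketone.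

Step 17
Reactants: 25 (3R,3aR,8aR)-3-isopropyl-6,8a-dimethyl-3-(triethylsilyloxy)-2,3,3a,5,8,8a-hexahydroazulen-4(1H)-one
Product: 26 (3R,3aR,8aR)-3-hydroxy-3-isopropyl-6,8a-dimethyl-2,3,3a,5,8,8a-hexahydroazulen-4(1H)-one
Conditions: HF·pyridine, pyridine, THF, 0 °C
Reagents that add atoms: none
Why: Buffered fluoride cleavage of the tertiary silyl ether frees the hydroxyl without the base or strong acid that would cause retro-aldol cleavage, dehydration or migration of C8=C9 into conjugation.

Step 18
Reactants: 26 (3R,3aR,8aR)-3-hydroxy-3-isopropyl-6,8a-dimethyl-2,3,3a,5,8,8a-hexahydroazulen-4(1H)-one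
Product: 27 (3R,3aS,4S,8aR)-3-isopropyl-6,8a-dimethyl-1,2,3,3a,4,5,8,8a-octahydroazulene-3,4-diol
Conditions: Me4NBH(OAc)3 (5 equiv), MeCN/AcOH (1:1), −30 → −20 °C
Reagents that add atoms: none
Why: Evans–Saksena reduction: the reagent does not reduce ketones by itself, so hydride can only be delivered within the alkoxyborohydride formed at the C4 hydroxyl, from the face that carries this oxygen, which sets C6 with the hydroxyl trans to the angular methyl (an external hydride would enter from the other face).

Step 19
Reactants: 28 (2E)-3-(4-hydroxyphenyl)prop-2-enoic acid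
Product: 30 (2E)-3-[4-(tert-butyldimethylsilyloxy)phenyl]prop-2-enoic acid, via bis-silyl derivative 29 (not isolated)
Conditions: TBSCl (2.4 equiv), imidazole, DMF, 23 °C; then AcOH/THF/H2O, 23 °C
Reagents that add atoms: tert-butyldimethylsilyl chloride, CC(C)(C)[Si](C)(C)Cl
Why: Silylation of phenol and acid followed by hydrolysis of the far more labile silyl ester leaves the aryl silyl ether in place.

Step 20
Reactants: 27 (3R,3aS,4S,8aR)-3-isopropyl-6,8a-dimethyl-1,2,3,3a,4,5,8,8a-octahydroazulene-3,4-diol; 30 (2E)-3-[4-(tert-butyldimethylsilyloxy)phenyl]prop-2-enoic acid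
Product: 31 (3R,3aS,4S,8aR)-3-hydroxy-3-isopropyl-6,8a-dimethyl-1,2,3,3a,4,5,8,8a-octahydroazulen-4-yl (2E)-3-[4-(tert-butyldimethylsilyloxy)phenyl]prop-2-enoate
Conditions: DCC, DMAP, CH2Cl2, 23 °C
Reagents that add atoms: none
Why: Steglich esterification; only the secondary C6 hydroxyl is acylated, the tertiary C4 hydroxyl being unreactive under these conditions.

Step 21
Reactants: 31 (3R,3aS,4S,8aR)-3-hydroxy-3-isopropyl-6,8a-dimethyl-1,2,3,3a,4,5,8,8a-octahydroazulen-4-yl (2E)-3-[4-(tert-butyldimethylsilyloxy)phenyl]prop-2-enoate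
Product: 32 (3R,3aS,4S,8aR)-3-hydroxy-3-isopropyl-6,8a-dimethyl-1,2,3,3a,4,5,8,8a-octahydroazulen-4-yl (2E)-3-(4-hydroxyphenyl)prop-2-enoate (CNP0265426.1)
Conditions: Bu4NF (1.1 equiv), AcOH (1.1 equiv), THF, 0 °C
Reagents that add atoms: none
Why: Fluoride cleaves the aryl silyl ether much faster than it can affect the hindered cinnamate ester, and acetic acid buffers the phenoxide.

## Compound list

1 | 2-hydroxy-4-methylbenzaldehyde | Cc1ccc(C=O)c(O)c1 | starting material
2 | 2-methoxy-4-methylbenzaldehyde | COc1cc(C)ccc1C=O | intermediate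
3 | malonic acid | OC(=O)CC(=O)O | starting material
4 | (2E)-3-(2-methoxy-4-methylphenyl)prop-2-enoic acid | COc1cc(C)ccc1/C=C/C(=O)O | intermediate
5 | 3-(2-methoxy-4-methylphenyl)propanoic acid | COc1cc(C)ccc1CCC(=O)O | intermediate
6 | N-ethyl-N-nitrosourea | CCN(N=O)C(N)=O | starting material
7 | diazoethane | CC=[N+]=[N-] | intermediate
8 | 3-(2-methoxy-4-methylphenyl)propanoyl chloride | COc1cc(C)ccc1CCC(=O)Cl | intermediate (not isolated)
9 | 2-diazo-5-(2-methoxy-4-methylphenyl)pentan-3-one | COc1cc(C)ccc1CCC(=O)C(C)=[N+]=[N-] | intermediate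
10 | norcaradiene tautomer of 11 (cyclopropane C1–C5–C10 closed; methyl on the cyclopropane face of the cyclohexadiene ring, C10–H on the other) | COC1=CC(C)=C[C@@H]2[C@@]3(C)C(=O)CC[C@@]123 | intermediate (not isolated)
11 | (8aR)-4-methoxy-6,8a-dimethyl-3,8a-dihydroazulen-1(2H)-one | COC1=C2CCC(=O)[C@]2(C)C=CC(C)=C1 | intermediate
12 | (8aR)-4-methoxy-6,8a-dimethyl-3,8a-dihydroazulen-1-yl trifluoromethanesulfonate | COC1=C2CC=C(OS(=O)(=O)C(F)(F)F)[C@]2(C)C=CC(C)=C1 | intermediate
13 | (8aR)-4-methoxy-6,8a-dimethyl-3,8a-dihydroazulene | COC1=C2CC=C[C@]2(C)C=CC(C)=C1 | intermediate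
14 | (8aS)-4-methoxy-6,8a-dimethyl-3,5,8,8a-tetrahydroazulene | CC1=CC[C@@]2(C)C=CCC2=C(OC)C1 | intermediate
15 | (8aR)-4-methoxy-6,8a-dimethyl-1,2,3,5,8,8a-hexahydroazulene | CC1=CC[C@@]2(C)CCCC2=C(OC)C1 | intermediate
16 | (8aR)-6,8a-dimethyl-3a-(phenylselanyl)-1,2,3,3a,8,8a-hexahydroazulen-4(5H)-one (C3a undefined) | CC1=CC[C@@]2(C)CCCC2([Se]c3ccccc3)C(=O)C1 | intermediate (not isolated)
17 | selenoxide of 16 (C3a and selenium undefined) | CC1=CC[C@@]2(C)CCCC2([Se](=O)c3ccccc3)C(=O)C1 | intermediate (not isolated)
18 | (8aR)-6,8a-dimethyl-1,2,8,8a-tetrahydroazulen-4(5H)-one | CC1=CC[C@@]2(C)CCC=C2C(=O)C1 | intermediate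
19 | isopropylmagnesium chloride | CC(C)[Mg]Cl | starting material
20 | (8aR)-3-isopropyl-6,8a-dimethyl-4-(trimethylsilyloxy)-1,2,3,5,8,8a-hexahydroazulene (C3 undefined) | CC1=CC[C@@]2(C)CCC(C(C)C)C2=C(O[Si](C)(C)C)C1 | intermediate
21 | (8aR)-3-isopropyl-6,8a-dimethyl-1,2,8,8a-tetrahydroazulen-4(5H)-one | CC1=CC[C@@]2(C)CCC(C(C)C)=C2C(=O)C1 | intermediate
22 | (4R,8aR)-3-isopropyl-6,8a-dimethyl-1,2,4,5,8,8a-hexahydroazulen-4-ol | CC1=CC[C@@]2(C)CCC(C(C)C)=C2[C@H](O)C1 | intermediate
23 | (3R,3aS,4R,8aR)-3,3a-epoxy-3-isopropyl-6,8a-dimethyl-1,2,3,3a,4,5,8,8a-octahydroazulen-4-ol | CC1=CC[C@@]2(C)CC[C@]3(C(C)C)O[C@]23[C@H](O)C1 | intermediate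
24 | 4-O-triethylsilyl ether of 23 | CC1=CC[C@@]2(C)CC[C@]3(C(C)C)O[C@]23[C@H](O[Si](CC)(CC)CC)C1 | intermediate (not isolated)
25 | (3R,3aR,8aR)-3-isopropyl-6,8a-dimethyl-3-(triethylsilyloxy)-2,3,3a,5,8,8a-hexahydroazulen-4(1H)-one | CC1=CC[C@@]2(C)CC[C@@](O[Si](CC)(CC)CC)(C(C)C)[C@@H]2C(=O)C1 | intermediate
26 | (3R,3aR,8aR)-3-hydroxy-3-isopropyl-6,8a-dimethyl-2,3,3a,5,8,8a-hexahydroazulen-4(1H)-one | CC1=CC[C@@]2(C)CC[C@@](O)(C(C)C)[C@@H]2C(=O)C1 | intermediate
27 | (3R,3aS,4S,8aR)-3-isopropyl-6,8a-dimethyl-1,2,3,3a,4,5,8,8a-octahydroazulene-3,4-diol | CC1=CC[C@@]2(C)CC[C@@](O)(C(C)C)[C@@H]2[C@@H](O)C1 | intermediate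
28 | (2E)-3-(4-hydroxyphenyl)prop-2-enoic acid (p-coumaric acid) | OC(=O)/C=C/c1ccc(O)cc1 | starting material
29 | tert-butyldimethylsilyl (2E)-3-[4-(tert-butyldimethylsilyloxy)phenyl]prop-2-enoate | CC(C)(C)[Si](C)(C)OC(=O)/C=C/c1ccc(O[Si](C)(C)C(C)(C)C)cc1 | intermediate (not isolated)
30 | (2E)-3-[4-(tert-butyldimethylsilyloxy)phenyl]prop-2-enoic acid | OC(=O)/C=C/c1ccc(O[Si](C)(C)C(C)(C)C)cc1 | intermediate
31 | (3R,3aS,4S,8aR)-3-hydroxy-3-isopropyl-6,8a-dimethyl-1,2,3,3a,4,5,8,8a-octahydroazulen-4-yl (2E)-3-[4-(tert-butyldimethylsilyloxy)phenyl]prop-2-enoate | CC1=CC[C@@]2(C)CC[C@@](O)(C(C)C)[C@@H]2[C@@H](OC(=O)/C=C/c2ccc(O[Si](C)(C)C(C)(C)C)cc2)C1 | intermediate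
32 | (3R,3aS,4S,8aR)-3-hydroxy-3-isopropyl-6,8a-dimethyl-1,2,3,3a,4,5,8,8a-octahydroazulen-4-yl (2E)-3-(4-hydroxyphenyl)prop-2-enoate | CC1=CC[C@@]2(C)CC[C@@](O)(C(C)C)[C@@H]2[C@@H](OC(=O)/C=C/c2ccc(O)cc2)C1 | target

## Step count and risks

Total step count: 21.
Longest linear sequence: 19 steps (1 → 32 through steps 1–3, 5–18, 20 and 21; steps 4 and 19 are side branches).

Steps most likely to fail:

1. Step 6. The copper–bis(oxazoline) catalyst may discriminate poorly between the arene enantiofaces when the carbenoid carbon carries a methyl group, and 1,2-hydride migration to the vinyl ketone may compete. Fallback: starting from 9, the cyclisation is run with achiral Rh2(OAc)4 (dirhodium tetraacetate, divalent rhodium) in CH2Cl2 to give the racemic azulenone F1. A Corey–Bakshi–Shibata reduction ((S)-2-methyl-CBS-oxazaborolidine, catecholborane, toluene, −78 °C) then turns the two enantiomers into diastereomers under reagent control, the (1R,8aR)-alcohol F2 (hydroxyl cis to the methyl) and the (1R,8aS)-alcohol F3, which are separated by chromatography. Oxidation of F2 with Dess–Martin periodinane (NaHCO3, CH2Cl2) returns to the route at 11.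

2. Step 16. The epoxide may ionise at C4 instead of C5, or the ring carbon C7 may migrate in place of hydride (ring contraction), and the silyl triflate may silylate the product ketone. Fallback: starting from 23, the C6 hydroxyl is oxidised with Dess–Martin periodinane to the epoxy ketone F4. Its Cα–O bond is then cleaved reductively with SmI2 (THF/MeOH, −90 °C), which gives the β-hydroxy ketone directly and returns to the route at 26. In this variant C5 is set by protonation of the samarium enolate and not stereospecifically.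

3. Step 18. Exchange of the hindered tertiary hydroxyl with the borohydride may be slow, and hydride delivery has to pass the angular methyl, so ketone may remain or the C6 epimer may form. Fallback: starting from 26, NaBH4 (MeOH, −20 °C) reduces the ketone from the open face to the 6-epi-diol F5. A Mitsunobu esterification of F5 with acid 30 (PPh3, diisopropyl azodicarboxylate, toluene, 0 → 23 °C) then forms the ester with inversion at C6 and returns to the route at 31.

Further compounds
F1 | step 6 | racemic 4-methoxy-6,8a-dimethyl-3,8a-dihydroazulen-1(2H)-one | COC1=C2CCC(=O)C2(C)C=CC(C)=C1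
F2 | step 6 | (1R,8aR)-4-methoxy-6,8a-dimethyl-1,2,3,8a-tetrahydroazulen-1-ol | COC1=C2CC[C@@H](O)[C@]2(C)C=CC(C)=C1
F3 | step 6 | (1R,8aS)-4-methoxy-6,8a-dimethyl-1,2,3,8a-tetrahydroazulen-1-ol | COC1=C2CC[C@@H](O)[C@@]2(C)C=CC(C)=C1
F4 | step 16 | (3R,3aR,8aR)-3,3a-epoxy-3-isopropyl-6,8a-dimethyl-2,3,3a,5,8,8a-hexahydroazulen-4(1H)-one | CC1=CC[C@@]2(C)CC[C@]3(C(C)C)O[C@]23C(=O)C1
F5 | step 18 | (3R,3aS,4R,8aR)-3-isopropyl-6,8a-dimethyl-1,2,3,3a,4,5,8,8a-octahydroazulene-3,4-diol | CC1=CC[C@@]2(C)CC[C@@](O)(C(C)C)[C@@H]2[C@H](O)C1
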